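Count turnovers, not minutes, in this flask.

    reagent in the reaction phase ⇌ reagent in the second phase, rate k1*([reagent in the reaction phase] - [reagent in the second phase]/K1) per volume of the first phase (K1 = 0.59, k1 = 0.00148 s⁻¹)
    substrate + reagent in the reaction phase → target (k2 = 0.00869 M⁻¹ s⁻¹)
    reagent in the reaction phase → decomposition product (k3 = 3.13 × 10⁻⁶ s⁻¹)
    reagent in the reaction phase + target → over-reaction product (k4 = 0.0395 M⁻¹ s⁻¹)
substrate 0.25 M; reagent in the second phase 2.00 equiv; time 4.0 min; volume of the second phase over the first 0.50
- the target standing at 4.0 min, as a percentage of the substrate charged
- part of the substrate charged that has reacted at 4.0 min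

**The clock.** Let N, the turnover count, be the rate constant of target formation times the time integral of [reagent in the reaction phase]; the substrate left is then the fraction a = exp(−N). Target formation and over-reaction share that concentration, so on this clock the crossing drops out: y = (a − a^κ)/(κ − 1). Here κ is the rate constant of over-reaction over that of target formation, the selectivity factor 4.55.

**Upper bound.** I first let nothing consume reagent. The reaction phase then fills toward 0.386 M with time constant 2.57 min, so N stays below 0.397 and conversion below 32.8%. The law rises until N reaches 0.427, so y stays below 14.3%.

**Lower bound.** Next I give the reaction phase a constant loss of 0.215 min⁻¹, which is what charged substrate, target at its ceiling and decomposition together would take. This two-tank system has time constants 2.15 min and 7.19 min. It gives N of at least 0.301, conversion of 26.0% and y of 13.7%.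

**The forecast.** It reads 14% and 28.2%, holding that “the run is largely transfer-limited”, and lies inside both brackets.

**The run.** The simulation gives 13.9% at 27.5% conversion, and the law on that conversion returns 13.9%. At 1.33 min the crossing was making reagent in the reaction phase 4.21 times as fast as it was used. By 4.00 min target, made 1.15 times as fast as used up, stood at 13.9% beside 13.6% over-reaction product. The neighbour read at 10 min shows 59.5% conversion, where the law gives 10.9% and that flask holds 11.0%.

The numbers come from no measurement; no experiment stands behind them.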